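Late in your flask the question is what the charge allows, so I start there, not at the early ratio. You asked for a quick number and your hunch was that isomer of the product A ends ahead of target. Here is what we have.

| setting | eta | gamma | flask |
|---|---|---|---|
| substrate | 1.6 M | 1.6 M | 1.6 M |
| reagent | 0.50 equiv | 0.75 equiv | 0.500 equiv |
| other conformer | 0.50 equiv | 0.50 equiv | 0.500 equiv |
| remark | the very flask that is asked about, followed so far | run made earlier |  |
| time |  |  | 10 d |

- eta (time / h: isomer of the product A / %, target / %): 3.00: 5.7, 6.1; 10.0: 12.9, 10.2; 15.0: 17.3, 7.7; 25.0: 19.1, 5.7; 40.0: 22.8, 5.0; 50.0: 24.1, 2.8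
- gamma (time / d: isomer of the product A / %, target / %): 1.67: 33.5, 8.0; 3.00: 37.8, 5.1; 5.00: 42.7, 4.2; 6.00: 45.8, 1.7; 8.00: 48.7, 0; 10.0: 48.9, 1.4

(readings scatter by 1 percentage point)

- ratio of isomer of the product A to target at 12 min
- ratio of isomer of the product A to target at 6.0 h
- ratio of isomer of the product A to target at 10 d
- which of isomer of the product A and target there is more of at 10 d

- the numbers in the tables scatter with a standard deviation of 1 percentage point

Add isomer of the product A and target in the gamma run and the sum reads 50.3 % at 10.0 d. Gamma's charge gives 50.0 % if you divide the equivalents of reagent by those of substrate and other conformer together, and if each reagent makes one product.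

So the quantity I carry is 33.3 % for your flask, the reagent ceiling C: reagent equivalents over substrate plus other conformer equivalents. Your flask holds less reagent than substrate and other conformer together, so reagent is the limiting reagent.

In eta, target falls from 10.2 % at 10.0 h to 2.8 % at 50.0 h while isomer of the product A climbs, so I expect that isomer to take nearly all of C by 10 d. Gamma's last target reading, 1.4 %, lies close to the scatter of 1 point. Used as a rough stand-in for your flask, although gamma had more reagent, it puts your ratio at 10 d near 23.8, and higher if target lies lower.

Early on I read eta directly: the ratio reads about 0.934 at 3.00 h and about 1.26 at 10.0 h, each with the scatter of its readings. I would take about the first for 12 min and a value between them for 6.0 h.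

The forecast, which also holds that “reagent is limiting”, gives ratios of 0.85, 1.1 and 60, with isomer of the product A ahead.

The flask gives 0.896, 1.21 and 103, with 32.6 % isomer of the product A against 0.316 % target at 10 d.

    substrate ⇌ other conformer (K = 1.00, k = 0.0400 h⁻¹)
    substrate + reagent ⇌ target (K = 1.40 M⁻¹, k = 0.0620 M⁻¹ h⁻¹)
    reagent + other conformer → isomer of the product A (k = 0.110 M⁻¹ h⁻¹)
    target ⇌ isomer of the product B (K = 0.700, k = 0.0300 h⁻¹)

In your flask, isomer of the product A stands at 97.9 % of C at 10 d, with reagent down to 0.34 % of its own charge. Now take a neighbouring flask, the same except for 0.120 equiv of other conformer. Its C is 44.6 %. At 10 d that neighbour holds 43.0 % isomer of the product A, 0.649 % target and 0.645 % isomer of the product B, and its ratio of isomer of the product A to target is 66.2.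

The runs were generated by integration with constants of no real substance, noise included.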